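**Retrosynthetic overview**

1. Numbering: C1 is the quaternary carbon bearing C15H2OAc; ring A is C1–C2–C3(OAc)–C4(OH)–C5(Me2)–C6; C6 is the cage apex, C7 the CH2 bridge, C8–C9–C10 the cyclopropane (C8 on C7, C9 on C1, C10 methylated), C11 the CHOAc bridge. The strategy rests on one feature: ring A is closed onto C1 and the cyclopropane onto C9, and C1/C9 are the two ends of one double bond of a norbornadiene (bridgeheads C6/C8, second double bond C10=C11).
2. Endgame: C3–OAc/C4–OH from a cis-diol cyclic orthoacetate; the cis-diol from the ring A diosphenol; the C11 carbinol from a C11 boronate by oxidation and reversible hydride transfer.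
3. Key disconnection: C1–C2 (ring A), C9–C10 (cyclopropane) and C11–B in one palladium domino from a bridgehead-tethered Z-β-triflyloxy enone.
4. Norbornadiene: intramolecular Diels–Alder reaction (C6–C1, C8–C9) of a cyclopentadiene whose C6 side chain carries a propiolate on the C4 carbinol; the lactone is then opened to C15H2OH and the C4 ketone. The diene comes from 3-ethoxycyclopentenone, isobutyronitrile and MeLi.
5. Ring order: cyclopentadiene ring (purchased) → bicyclo[2.2.1] core with a temporary lactone → ring A and cyclopropane together in the key step.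

Key step: step 10

Remark (assumption): 6, 7 and 9 are drawn as the cyclopentadiene tautomer that cyclises; the tautomers interconvert by 1,5-hydrogen shifts.
Remark (assumption): no facial preference is assumed in step 4; the C4 carbinol centre serves as a resolving handle, the two facial cycloadducts are taken to be separable by chromatography, and only the one with the bicycle configuration drawn for 10 is carried on.

**Step 1**
Reactants: 1 3-ethoxycyclopent-2-en-1-one; 2 isobutyronitrile
Product: 3 2-methyl-2-(3-oxocyclopent-1-en-1-yl)propanenitrile
Conditions: LiN(i-Pr)2, THF, −78 °C; add 1, −78 → 0 °C; then 1 M HCl, rt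
Reagents that add atoms: water, O
Why: Stork–Danheiser-type alkylative transposition: the lithiated nitrile adds to the vinylogous ester and acid work-up expels ethanol, which leads to the same 3-substituted enone whether the first attack is at the carbonyl or at the alkoxy-bearing carbon; no stereocentre is formed.

**Step 2**
Reactants: 3 2-methyl-2-(3-oxocyclopent-1-en-1-yl)propanenitrile
Product: 6 3-methyl-3-(3-methylcyclopenta-1,3-dien-1-yl)butan-2-one, via dilithio adduct 4 (not isolated), via hydroxy ketone 5 (not isolated)
Conditions: MeLi (3 equiv), Et2O, −78 °C → rt; then 2 M HCl, THF, rt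
Reagents that add atoms: methyllithium, [Li]C; water, O
Why: Organolithium addition then acid-mediated hydrolysis and E1 dehydration: MeLi adds 1,2 to the enone carbonyl in the cold and once to the nitrile, which has no α-hydrogen, on warming; aqueous acid hydrolyses the ketimine to the methyl ketone and ionises the tertiary allylic alcohol to an allyl cation that loses a proton to give the cyclopentadiene, so the transient carbinol centre is of no consequence.

**Step 3**
Reactants: 6 3-methyl-3-(3-methylcyclopenta-1,3-dien-1-yl)butan-2-one
Product: 7 (2R)-3-methyl-3-(3-methylcyclopenta-1,3-dien-1-yl)butan-2-ol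
Conditions: (S)-2-methyl-CBS-oxazaborolidine (20 mol%), catecholborane, toluene, −78 °C; aq. NaOH work-up
Reagents that add atoms: none
Why: Corey–Bakshi–Shibata reduction of a tert-alkyl methyl ketone, a substrate class with maximal steric difference between the two flanks, so the (S)-catalyst should deliver hydride to the face that gives the (R)-carbinol with high enantioselectivity, and catecholborane at low temperature does not hydroborate the diene.

**Step 4**
Reactants: 7 (2R)-3-methyl-3-(3-methylcyclopenta-1,3-dien-1-yl)butan-2-ol; 8 propiolic acid
Product: 10 tricyclic lactone (norbornadiene with bridgeheads C6/C8; δ-lactone C1–C15(=O)–O–C4–C5–C6; 4R; methyl on C10), via propiolate ester 9 (not isolated)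
Conditions: DCC, DMAP (5 mol%), CH2Cl2, −20 → 0 °C; filter; toluene, BHT, 80 °C; chromatography
Reagents that add atoms: none
Why: Steglich esterification followed by an intramolecular Diels–Alder reaction: only the tautomer with the side chain on a diene terminus can reach the ynoate and the unsubstituted terminus C8 reacts faster than the methyl-bearing C10, so the tether dictates C6–C1 and C8–C9 bond formation, while the gem-dimethyl group and the reactive diene offset the ester rotamer penalty; the bridgehead centres C6 and C8 form on either diene face with little bias from C4 (its methyl group is outside in both transition states), so the facial diastereomer with the mirror-image bicycle is removed by chromatography and 10 carries the enantiomeric purity of 7.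

**Step 5**
Reactants: 10 tricyclic lactone
Product: 11 norbornadiene diol (C15H2OH on C1; (4R)-CH(OH)CH3 on C5)
Conditions: i-Bu2AlH (4 equiv), CH2Cl2, −78 → 0 °C; aq. potassium sodium tartrate
Reagents that add atoms: none
Why: Hydride reduction of a conjugated lactone: i-Bu2AlH reduces the carbonyl 1,2 through the lactol stage to the primary allylic alcohol and liberates the C4 carbinol, no stereocentre being touched.

**Step 6**
Reactants: 11 norbornadiene diol
Product: 12 primary TBS ether of 11 (C15H2OTBS; C4–OH free)
Conditions: TBSCl (1.05 equiv), imidazole, CH2Cl2, 0 °C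
Reagents that add atoms: tert-butyldimethylsilyl chloride, CC(C)(C)[Si](C)(C)Cl
Why: Selective silyl ether formation: the unhindered primary allylic hydroxyl reacts far faster than the secondary hydroxyl next to the quaternary C5.

**Step 7**
Reactants: 12 primary TBS ether
Product: 13 methyl ketone (C4=O with CH3 as future C3; C15H2OTBS)
Conditions: Dess–Martin periodinane, pyridine, CH2Cl2, rt
Reagents that add atoms: none
Why: Dess–Martin oxidation of the secondary alcohol gives the methyl ketone and removes the C4 stereocentre once it has served as resolving handle.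

**Step 8**
Reactants: 13 methyl ketone
Product: 14 β-keto aldehyde as its Z-enol (C4(=O)–C3H=C2H–OH)
Conditions: NaH, HCO2Et, EtOH (cat.), THF, 0 °C → rt; AcOH
Reagents that add atoms: ethyl formate, CCOC=O
Why: Crossed Claisen condensation with ethyl formate: C5 is quaternary, so the ketone enolises only at its methyl group, and the β-keto aldehyde is obtained as the hydrogen-bonded Z-enol.

**Step 9**
Reactants: 14 β-keto aldehyde Z-enol
Product: 15 Z-β-triflyloxy enone on the norbornadiene bridgehead (C4(=O)–C3H=C2H–OTf; C15H2OTBS on C1; methyl on C10)
Conditions: LiOTf, Et3N, Tf2O, CH2Cl2, −78 °C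
Reagents that add atoms: trifluoromethanesulfonic anhydride, O=S(=O)(OS(=O)(=O)C(F)(F)F)C(F)(F)F
Why: Stereoselective enol triflate formation from a 1,3-dicarbonyl compound: the lithium-chelated, U-shaped enolate is sulfonylated at the unhindered aldehyde-derived oxygen and keeps the Z geometry, which places the C2–O bond (later C2–Pd) cis to C4 as ring A requires.

**Step 10**
Reactants: 15 Z-β-triflyloxy enone; 16 bis(pinacolato)diboron
Product: 17 cage enone boronate (ring A C1–C2=C3–C4(=O)–C5Me2–C6 on the nortricyclene; C2 syn to C11, C15H2OTBS syn to C7; Bpin on C11 pointing toward C1)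
Conditions: Pd2(dba)3 (2.5 mol%), P(o-tolyl)3 (6 mol%), KOAc (3 equiv), 1,4-dioxane, 60 °C
Reagents that add atoms: none
Why: Proposed new method: zerovalent palladium adds oxidatively to the vinylogous acyl triflate, the cationic vinylpalladium carbopalladates the strained C1=C9 bond at C1 (6-exo-trig, syn; closes ring A and makes C1 quaternary), the resulting C9–Pd bond has no accessible β-hydrogen and inserts the facing C10=C11 bond (3-exo-trig, syn; closes the cyclopropane C8–C9–C10), and the C11–Pd bond, flanked by the quaternary C6 and C10, is intercepted by acetate-assisted transmetalation with B2pin2 and C–B reductive elimination. The closest known reaction types are domino Heck/borylation sequences that trap β-hydrogen-free alkylpalladium intermediates and the arylpalladium additions to norbornadiene that end in nortricyclyl-palladium species; their combination on a bridgehead-tethered vinyl triflate with a secondary, doubly neopentyl C–Pd bond is new. C1 is set by delivery to the endo face, on which the electron-poor metal stays coordinated to the C10=C11 bond, so C2 ends syn to C11 and C15 syn to C7; C9 and C10 are fixed by the two syn insertions within the rigid bicycle, and C11 receives palladium, then boron with retention, on the side facing C1 (inverted in steps 13 and 14). The step needs endo over exo attack and 6-exo over 7-endo closure: the three-atom tether from the bridgehead favours the six-membered ring, one bulky phosphine and the triflate counter-ion leave a coordination site for the second double bond, and an exo adduct has no cyclopropane-forming path and can revert by β-carbon elimination while the endo adduct is drained forward.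

**Step 11**
Reactants: 17 cage enone boronate
Product: 18 saturated cage ketone boronate (C2H2–C3H2; C4=O)
Conditions: H2 (1 atm), 10% Pd/C, EtOAc, rt
Reagents that add atoms: none
Why: Heterogeneous catalytic hydrogenation of the cis-disubstituted enone double bond; the alkyl boronate, the silyl ether and the nortricyclene cyclopropane are stable to Pd/C at one atmosphere, no stereocentre is formed, and saturating the enone first means that the C11 alkoxide of the next step, which lies next to C2, never faces a Michael acceptor.

**Step 12**
Reactants: 18 saturated cage ketone boronate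
Product: 19 C11 alcohol (hydroxyl pointing toward C1; C4=O)
Conditions: 30% H2O2, 2 M NaOH, THF, 0 °C → rt
Reagents that add atoms: hydrogen peroxide, OO
Why: Oxidation of a carbon–boron bond by alkaline hydrogen peroxide proceeds by 1,2-migration with retention, so the hydroxyl appears on C11 on the side facing C1, which is the epimer opposite to the target.

**Step 13**
Reactants: 19 C11 alcohol
Product: 20 C4,C11-diketone
Conditions: Dess–Martin periodinane, pyridine, CH2Cl2, rt
Reagents that add atoms: none
Why: Dess–Martin oxidation of the hindered secondary alcohol gives the non-enolisable cyclopropyl ketone and so erases the wrongly configured C11 centre.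

**Step 14**
Reactants: 20 C4,C11-diketone
Product: 22 diol (C11–OH pointing toward C7; C4–OH equatorial on the C15 face), via C11-epimeric diol 21 (not isolated)
Conditions: Al(OiPr)3 (3 equiv), i-PrOH/toluene, acetone (0.2 equiv), sealed, 100 °C; aq. potassium sodium tartrate
Reagents that add atoms: none
Why: Meerwein–Ponndorf–Verley reduction kept reversible by the acetone left in the flask: hydride is first delivered to C11 from the open C7 side to give 21, which is re-oxidised and drained to the more stable epimer whose hydroxyl points to C7 and away from the C2 methylene, while C4 takes the equatorial hydroxyl that avoids the syn-axial C11; hydride transfer, unlike dissolving-metal reduction, leaves the cyclopropyl ketone ring intact.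

**Step 15**
Reactants: 22 diol
Product: 23 hydroxy ketone (C4=O; C11–OH pointing toward C7)
Conditions: TEMPO (10 mol%), PhI(OAc)2 (1.1 equiv), CH2Cl2, rt
Reagents that add atoms: none
Why: Chemoselective oxoammonium (TEMPO) oxidation: this oxidant is very sensitive to hindrance, so the C4 carbinol with one quaternary neighbour should be oxidised while the C11 carbinol between the quaternary C6 and C10 is left, and any over-oxidised material is 20 and is returned to step 14.

**Step 16**
Reactants: 23 hydroxy ketone
Product: 25 diosphenol (C2=C3(OH)–C4=O), via 3-hydroperoxy ketone 24 (not isolated)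
Conditions: KOtBu (3 equiv), O2 (1 atm), t-BuOH/THF, rt; AcOH
Reagents that add atoms: dioxygen, O=O
Why: Base-mediated autoxidation of a ketone enolate: enolisation is possible only toward C3, the enolate takes up oxygen to give hydroperoxide 24, and this loses water to the 1,2-dicarbonyl compound, which is obtained as its enol tautomer, the diosphenol, as is usual for 2,2-dimethylcyclohexanones.

**Step 17**
Reactants: 25 diosphenol
Product: 27 triol (C3–OH axial; C4–OH equatorial; both on the C15 face; C11–OH toward C7), via 3-hydroxy-4-ketone 26 (not isolated)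
Conditions: NaBH4, EtOH, 0 °C
Reagents that add atoms: none
Why: Substrate-controlled borohydride reduction of 25 through its diketo tautomer: C3 is attacked on the face away from the syn-axial C15 and the axial C5 methyl, which gives the axial alkoxide of 26 on the C15 face, and C4 is then attacked anti to this adjacent axial C–O bond and away from the axial methyl, which gives the equatorial hydroxyl cis to it.

**Step 18**
Reactants: 27 triol
Product: 28 C3/C4 cyclic methyl orthoacetate (C11–OH free; C15H2OTBS)
Conditions: MeC(OMe)3, PPTS (cat.), CH2Cl2, rt; Et3N quench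
Reagents that add atoms: trimethyl orthoacetate, COC(C)(OC)OC
Why: Acid-catalysed orthoester exchange: only the cis-vicinal C3/C4 diol can close the five-membered cyclic orthoacetate, the hindered C11 hydroxyl stays free, and the new orthoester carbon is formed as a mixture that is of no consequence.

**Step 19**
Reactants: 28 cyclic orthoacetate
Product: 29 orthoacetate diol (C15H2OH; C11–OH)
Conditions: Bu4NF, THF, 0 °C → rt
Reagents that add atoms: none
Why: Fluoride-mediated desilylation frees the primary C15 hydroxyl, and the cyclic orthoester is stable to the basic medium.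

**Step 20**
Reactants: 29 orthoacetate diol
Product: 30 orthoacetate diacetate (C15–OAc; C11–OAc)
Conditions: Ac2O, Et3N, DMAP, CH2Cl2, 40 °C
Reagents that add atoms: acetic anhydride, CC(=O)OC(C)=O
Why: DMAP-catalysed acetylation esterifies the primary C15 hydroxyl at once and the hindered C11 hydroxyl on gentle warming, while the C3 and C4 oxygens stay masked.

**Step 21**
Reactants: 30 orthoacetate diacetate
Product: 32 CNP0197219.1 (C3–OAc; C4–OH; C11–OAc; C15–OAc), via hemiorthoester 31 (not isolated)
Conditions: AcOH/H2O (4:1), rt
Reagents that add atoms: water, O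
Why: Mild acid hydrolysis of a cyclic orthoester on a cis-diol passes through hemiorthoester 31, which collapses so that the axial oxygen (C3) keeps the acetyl group and the equatorial oxygen (C4) is freed, the established regiochemistry of this opening; no base follows, so the acetate cannot migrate.

**Compound list**

1 | 3-ethoxycyclopent-2-en-1-one | CCOC1=CC(=O)CC1 | starting material
2 | isobutyronitrile | CC(C)C#N | starting material
3 | 2-methyl-2-(3-oxocyclopent-1-en-1-yl)propanenitrile | CC(C)(C#N)C1=CC(=O)CC1 | intermediate
4 | dilithio adduct (lithium alkoxide and N-lithio ketimine; racemic carbinol carbon) | CC(=N[Li])C(C)(C)C1=CC(C)(O[Li])CC1 | intermediate (not isolated)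
5 | 3-(3-hydroxy-3-methylcyclopent-1-en-1-yl)-3-methylbutan-2-one (racemic) | CC(=O)C(C)(C)C1=CC(C)(O)CC1 | intermediate (not isolated)
6 | 3-methyl-3-(3-methylcyclopenta-1,3-dien-1-yl)butan-2-one | CC(=O)C(C)(C)C1=CC(C)=CC1 | intermediate
7 | (2R)-3-methyl-3-(3-methylcyclopenta-1,3-dien-1-yl)butan-2-ol | C[C@@H](O)C(C)(C)C1=CC(C)=CC1 | intermediate
8 | propiolic acid | C#CC(=O)O | starting material
9 | (2R)-3-methyl-3-(3-methylcyclopenta-1,3-dien-1-yl)butan-2-yl prop-2-ynoate | C#CC(=O)O[C@H](C)C(C)(C)C1=CC(C)=CC1 | intermediate (not isolated)
10 | tricyclic lactone, 4R, bicycle as in 15 (seen from C5 along C6→C8: C1, C11, C7 counter-clockwise) | O=C3O[C@H](C)C(C)(C)[C@]12C[C@H](C=C13)C(C)=C2 | intermediate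
11 | norbornadiene diol (C15H2OH; 4R carbinol) | C[C@@H](O)C(C)(C)[C@]12C[C@H](C=C1CO)C(C)=C2 | intermediate
12 | primary TBS ether of 11 | C[C@@H](O)C(C)(C)[C@]12C[C@H](C=C1CO[Si](C)(C)C(C)(C)C)C(C)=C2 | intermediate
13 | methyl ketone | CC(=O)C(C)(C)[C@]12C[C@H](C=C1CO[Si](C)(C)C(C)(C)C)C(C)=C2 | intermediate
14 | β-keto aldehyde, Z-enol form | O=C(/C=C\O)C(C)(C)[C@]12C[C@H](C=C1CO[Si](C)(C)C(C)(C)C)C(C)=C2 | intermediate
15 | Z-β-triflyloxy enone (key-step precursor) | O=C(/C=C\OS(=O)(=O)C(F)(F)F)C(C)(C)[C@]12C[C@H](C=C1CO[Si](C)(C)C(C)(C)C)C(C)=C2 | intermediate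
16 | bis(pinacolato)diboron | CC1(C)OB(OC1(C)C)B1OC(C)(C)C(C)(C)O1 | starting material
17 | cage enone with C11 boronate (Bpin toward C1) | CC(C)(C)[Si](C)(C)OC[C@]12C=CC(=O)C(C)(C)[C@]13C[C@@H]1[C@H]2[C@]1(C)[C@@H]3B4OC(C)(C)C(C)(C)O4 | intermediate
18 | saturated cage ketone with C11 boronate | CC(C)(C)[Si](C)(C)OC[C@]12CCC(=O)C(C)(C)[C@]13C[C@@H]1[C@H]2[C@]1(C)[C@@H]3B4OC(C)(C)C(C)(C)O4 | intermediate
19 | cage C4 ketone, C11–OH toward C1 | CC(C)(C)[Si](C)(C)OC[C@]12CCC(=O)C(C)(C)[C@]13C[C@@H]1[C@H]2[C@]1(C)[C@@H]3O | intermediate
20 | cage C4,C11-diketone | CC(C)(C)[Si](C)(C)OC[C@]12CCC(=O)C(C)(C)[C@]13C[C@@H]1[C@H]2[C@]1(C)C3=O | intermediate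
21 | cage diol, C11–OH toward C1 (kinetic epimer), C4–OH equatorial | CC(C)(C)[Si](C)(C)OC[C@]12CC[C@H](O)C(C)(C)[C@]13C[C@@H]1[C@H]2[C@]1(C)[C@@H]3O | intermediate (not isolated)
22 | cage diol, C11–OH toward C7, C4–OH equatorial | CC(C)(C)[Si](C)(C)OC[C@]12CC[C@H](O)C(C)(C)[C@]13C[C@@H]1[C@H]2[C@]1(C)[C@H]3O | intermediate
23 | cage C4 ketone, C11–OH toward C7 | CC(C)(C)[Si](C)(C)OC[C@]12CCC(=O)C(C)(C)[C@]13C[C@@H]1[C@H]2[C@]1(C)[C@H]3O | intermediate
24 | 3-hydroperoxy-4-ketone (C3 unassigned) | CC(C)(C)[Si](C)(C)OC[C@]12CC(OO)C(=O)C(C)(C)[C@]13C[C@@H]1[C@H]2[C@]1(C)[C@H]3O | intermediate (not isolated)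
25 | diosphenol (C2=C3(OH)–C4=O) | CC(C)(C)[Si](C)(C)OC[C@]12C=C(O)C(=O)C(C)(C)[C@]13C[C@@H]1[C@H]2[C@]1(C)[C@H]3O | intermediate
26 | 3-hydroxy-4-ketone, C3–OH axial on the C15 face | CC(C)(C)[Si](C)(C)OC[C@]12C[C@H](O)C(=O)C(C)(C)[C@]13C[C@@H]1[C@H]2[C@]1(C)[C@H]3O | intermediate (not isolated)
27 | triol (cis-C3,C4-diol on the C15 face; C11–OH toward C7) | CC(C)(C)[Si](C)(C)OC[C@]12C[C@H](O)[C@H](O)C(C)(C)[C@]13C[C@@H]1[C@H]2[C@]1(C)[C@H]3O | intermediate
28 | C3/C4 cyclic methyl orthoacetate (orthoester carbon as a mixture) | CC(C)(C)[Si](C)(C)OC[C@]12C[C@@H]4OC(C)(OC)O[C@@H]4C(C)(C)[C@]13C[C@@H]1[C@H]2[C@]1(C)[C@H]3O | intermediate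
29 | orthoacetate with free C15–OH and C11–OH | OC[C@]12C[C@@H]4OC(C)(OC)O[C@@H]4C(C)(C)[C@]13C[C@@H]1[C@H]2[C@]1(C)[C@H]3O | intermediate
30 | orthoacetate C11,C15-diacetate | CC(=O)OC[C@]12C[C@@H]4OC(C)(OC)O[C@@H]4C(C)(C)[C@]13C[C@@H]1[C@H]2[C@]1(C)[C@H]3OC(C)=O | intermediate
31 | hemiorthoester (2-hydroxy-2-methyl-1,3-dioxolane on C3/C4) | CC(=O)OC[C@]12C[C@@H]4OC(C)(O)O[C@@H]4C(C)(C)[C@]13C[C@@H]1[C@H]2[C@]1(C)[C@H]3OC(C)=O | intermediate (not isolated)
32 | CNP0197219.1 | CC(=O)OC[C@]12C[C@H](OC(C)=O)[C@H](O)C(C)(C)[C@]13C[C@@H]1[C@H]2[C@]1(C)[C@H]3OC(C)=O | target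

**Step count**

Total: 21 steps. Longest linear sequence: 21 steps (1 → 32); 8 and 16 enter as purchased reagents.

**Steps most likely to fail**

1. Step 10 (the step with the label). What may go wrong: boron transfer to the buried C11–palladium bond is too slow, so the alkylpalladium reverts by β-carbon elimination or is lost by protodepalladation before it is trapped. Fallback with known reactions, setting out from 15 and returning at 19: the cascade is run under CO (1 atm) with Me4Sn, Pd2(dba)3 and P(2-furyl)3 in dioxane, so that the C11–Pd bond is captured by fast CO insertion and carbonylative Stille coupling to give the C11-acetyl cage enone F1. Baeyer–Villiger oxidation (mCPBA, NaHCO3, CH2Cl2), in which the cage carbon migrates with retention and the conjugated ring A ketone is inert, should give the C11-acetoxy cage enone F2. Hydrogenation (H2, Pd/C) gives the saturated keto acetate F3, and methanolysis (K2CO3, MeOH) gives 19.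

2. Step 4. What may go wrong: cycloaddition through the disfavoured ester rotamer is slow, so tautomer scrambling toward closure at the methyl-bearing terminus and dimerisation of the diene compete. Fallback setting out from 7 and returning at 11: transacetalisation of 7 with 3,3-diethoxyprop-1-yne (PPTS, toluene, removal of ethanol) gives the mixed propargylic acetal F4. Catalytic TMSOTf at −78 °C ionises it to an alkynyl oxocarbenium ion, a much stronger dienophile without an ester rotamer problem, and the ionic intramolecular Diels–Alder reaction gives the cyclic acetal F5, whose facial diastereomers are separated as in the main route. Aqueous AcOH gives the lactol F6, and NaBH4 reduces it to 11.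

3. Step 14. What may go wrong: hydride transfer to and from the doubly neopentyl C11 centre is too slow for equilibration, so the kinetic epimer persists. Fallback setting out from 19 and returning at 23, with steps 13 to 15 bypassed: MsCl/Et3N converts 19 into the C11 mesylate F7. Buffered acetolysis (AcOH, KOAc, 60 °C) ionises it to a cyclopropylcarbinyl cation of the nortricyclyl type, which acetate should capture on the open C7 side to give the inverted C11 acetate F8. Methanolysis (K2CO3, MeOH) gives 23.

**Further compounds**

F1 | step 10 | C11-acetyl cage enone (acetyl toward C1) | CC(C)(C)[Si](C)(C)OC[C@]12C=CC(=O)C(C)(C)[C@]13C[C@@H]1[C@H]2[C@]1(C)[C@@H]3C(C)=O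
F2 | step 10 | C11-acetoxy cage enone (acetate toward C1) | CC(C)(C)[Si](C)(C)OC[C@]12C=CC(=O)C(C)(C)[C@]13C[C@@H]1[C@H]2[C@]1(C)[C@@H]3OC(C)=O
F3 | step 10 | saturated C4 ketone with C11 acetate toward C1 | CC(C)(C)[Si](C)(C)OC[C@]12CCC(=O)C(C)(C)[C@]13C[C@@H]1[C@H]2[C@]1(C)[C@@H]3OC(C)=O
F4 | step 4 | mixed ethyl propargylic acetal of 7 (acetal carbon unassigned) | CCOC(C#C)O[C@H](C)C(C)(C)C1=CC(C)=CC1
F5 | step 4 | cyclic ethyl acetal cycloadduct (C15 acetal carbon unassigned) | CCOC3O[C@H](C)C(C)(C)[C@]12C[C@H](C=C13)C(C)=C2
F6 | step 4 | lactol (C15 unassigned) | OC3O[C@H](C)C(C)(C)[C@]12C[C@H](C=C13)C(C)=C2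
F7 | step 14 | C11 mesylate of 19 | CC(C)(C)[Si](C)(C)OC[C@]12CCC(=O)C(C)(C)[C@]13C[C@@H]1[C@H]2[C@]1(C)[C@@H]3OS(C)(=O)=O
F8 | step 14 | C4 ketone with inverted C11 acetate (toward C7) | CC(C)(C)[Si](C)(C)OC[C@]12CCC(=O)C(C)(C)[C@]13C[C@@H]1[C@H]2[C@]1(C)[C@H]3OC(C)=O
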